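Ciwujiatone is treated as the ring-opened aryl ketone of a cis-fused furo[3,4-c]furan-1-one, so that ring fusion locks the cis C3/C4 pair of its tetrahydrofuran ring (O1, C2 aryl, C3 CH2OH, C4 aroyl, C5 H2). Everything rests on cutting C4–C5. The key step inserts formaldehyde into the donor–acceptor bond of an enantiopure, all-cis 6-aryl-3-oxabicyclo[3.1.0]hexan-2-one: oxygen takes benzylic C2 with inversion, then the ketene acetal carbon C4 closes the ring on the O=CH2 carbon. It exploits the 1,3-relation between the benzylic C2–O1 bond and carbonyl-bearing C4. The precursor, a cyclopropane-fused lactone, comes from a (Z)-cinnamyl diazoacetate; one aryl bromide supplies both arenes.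

Key step: step 6

Remark: in names, Ar = 3,5-dimethoxy-4-(triisopropylsilyloxy)phenyl. The SMILES are written in full.
Assumption: the sense of induction of Rh2(5R-MEPY)4 is taken over from simple allyl and (Z)-alkenyl diazoacetates. If it proved opposite, the equally available Rh2(5S-MEPY)4 would be used.

Step 1
Reactants: 1 4-bromo-2,6-dimethoxyphenol
Product: 2 (4-bromo-2,6-dimethoxyphenoxy)triisopropylsilane
Conditions: TIPSCl, imidazole, DMAP (cat.), DMF, 40 °C
Reagents that add atoms: triisopropylsilyl chloride, CC(C)[Si](Cl)(C(C)C)C(C)C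
Why: Imidazole-promoted O-silylation of a phenol; the bulky TIPS ether should survive amine bases, BuLi and silyl triflate, keeps the para oxygen a π-donor for step 6 and falls to fluoride at the end.

Step 2
Reactants: 2 (4-bromo-2,6-dimethoxyphenoxy)triisopropylsilane; 3 prop-2-yn-1-ol
Product: 4 3-Ar-prop-2-yn-1-ol
Conditions: Pd(PhCN)2Cl2 (3 mol %), P(t-Bu)3·HBF4 (6 mol %), CuI (2 mol %), i-Pr2NH, dioxane, rt
Reagents that add atoms: none
Why: Sonogashira coupling; the bulky, electron-rich phosphine makes oxidative addition of zerovalent palladium into the electron-rich aryl bromide feasible at room temperature, and the free propargylic OH is tolerated.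

Step 3
Reactants: 4 3-Ar-prop-2-yn-1-ol
Product: 5 (Z)-3-Ar-prop-2-en-1-ol
Conditions: H2 (1 atm), Pd/CaCO3 poisoned with Pb(OAc)2, quinoline, EtOAc, rt, stopped after 1 equiv H2
Reagents that add atoms: none
Why: Syn semihydrogenation of an alkyne on a lead-poisoned palladium surface, which sets the Z geometry that later becomes the endo (all-cis) position of the aryl group.

Step 4
Reactants: 5 (Z)-3-Ar-prop-2-en-1-ol
Product: 7 (Z)-3-Ar-prop-2-en-1-yl diazoacetate, via bromoacetate 6 (not isolated)
Conditions: BrCH2COBr, NaHCO3, MeCN, 0 °C; then TsNHNHTs, DBU, THF, 0 °C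
Reagents that add atoms: bromoacetyl bromide, O=C(Br)CBr; N,N'-ditosylhydrazine, Cc1ccc(cc1)S(=O)(=O)NNS(=O)(=O)c1ccc(C)cc1
Why: O-Acylation followed by the ditosylhydrazine route to diazoacetates (N-alkylation by the bromoacetate, then two base-induced sulfinate eliminations), mild enough to leave the Z-alkene and the silyl ether untouched.

Step 5
Reactants: 7 (Z)-3-Ar-prop-2-en-1-yl diazoacetate
Product: 8 (1S,5R,6S)-6-Ar-3-oxabicyclo[3.1.0]hexan-2-one (aryl endo, all-cis cyclopropane)
Conditions: Rh2(5R-MEPY)4 (dirhodium tetrakis[methyl (5R)-2-oxopyrrolidine-5-carboxylate], 1 mol %), CH2Cl2, reflux, slow addition of 7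
Reagents that add atoms: none
Why: Intramolecular carbene cyclopropanation with a chiral dirhodium carboxamidate, a catalyst class at its best with (Z)-allylic diazoacetates: concerted syn addition carries the Z geometry into the endo aryl group, the tether forces the cis lactone, and the catalyst pocket picks the alkene face and so fixes all three centres (C5 and C1 become C3 and C4 of the target, C6 becomes C2 after inversion).

Step 6
Reactants: 8 (1S,5R,6S)-6-Ar-3-oxabicyclo[3.1.0]hexan-2-one
Product: 10 (3aR,4S,6aR)-4-Ar-tetrahydro-1H,3H-furo[3,4-c]furan-1-one (cis-fused, aryl exo), via oxocarbenium ketene acetal 9 (not isolated)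
Conditions: 1,3,5-trioxane (3 equiv), TMSOTf (0.2 equiv), 2,6-di-tert-butyl-4-methylpyridine (0.1 equiv), 4 Å MS, CH2Cl2, −40 → 0 °C; Et3N quench
Reagents that add atoms: 1,3,5-trioxane (source of one formaldehyde unit), C1OCOCO1
Why: Proposed new method: TMSOTf silylates the lactone carbonyl of 8, formaldehyde (or a trioxane oxygen that then sheds two CH2O) attacks the benzylic cyclopropane carbon C6 from the rear of the C1–C6 bond, and the silyl ketene acetal/oxocarbenium ion 9 so formed collapses by an intramolecular Mukaiyama aldol-type addition that joins the lactone α-carbon (C6a of 10, C4 of the target) to the O=CH2 carbon (C6 of 10, C5 of the target) and returns TMSOTf. The closest known reaction type is the Lewis-acid-catalysed (3+2) annulation of aldehydes with 2-arylcyclopropane-1,1-diesters, where the aldehyde oxygen opens the ring with inversion and the malonate carbon closes the tetrahydrofuran; new are the single lactone acceptor, offset by O-silylation and by the strain of the all-cis bicycle, and formaldehyde as partner. The only ring closed, the tetrahydrofuran, forms in a 5-(enolexo)-endo-trig mode, formally disfavoured but usual for oxocarbenium ions, as in Prins–pinacol and oxonia-Cope/aldol routes to 3-acyltetrahydrofurans. The benzylic centre (C4 of 10, C2 of the target) arises by inversion of the endo-aryl carbon and therefore ends exo and trans to the CH2O arm, while the α-carbon can bond only on the face that gives the cis-fused bicyclo[3.3.0] system and is thus controlled by the untouched neighbour C3a; a looser, cation-like opening should still favour the exo-aryl isomer, since the endo closure forces the aryl group into the concave face. Needed are cleavage of C1–C6 rather than C1–C5 or C5–C6, secured because only this bond is both benzylic to the donor and aligned with the carbonyl π system, and capture by formaldehyde before proton loss or Friedel–Crafts attack, for which excess trioxane, low temperature, a hindered pyridine and the tethered, highly nucleophilic ketene acetal are provided.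

Step 7
Reactants: 10 (3aR,4S,6aR)-4-Ar-tetrahydro-1H,3H-furo[3,4-c]furan-1-one; 2 (4-bromo-2,6-dimethoxyphenoxy)triisopropylsilane
Product: 13 [(3R,4R,5S)-5-Ar-4-(hydroxymethyl)tetrahydrofuran-3-yl](Ar)methanone (bis-TIPS ciwujiatone), via aryllithium 11 (not isolated), via lithium hemiketalate 12 (not isolated)
Conditions: 2 (1.15 equiv), n-BuLi (1.1 equiv), THF, −78 °C; then 10, THF, −78 °C; AcOH/THF quench at −78 °C
Reagents that add atoms: none
Why: Bromine–lithium exchange and single 1,2-addition of the aryllithium to a γ-lactone, whose tetrahedral lithium hemiketalate persists at −78 °C and blocks a second addition; no stereocentre is touched, and the cold acetic acid quench should release the cis γ-hydroxy ketone (in equilibrium with its bicyclic lactol) without enolisation at C4.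

Step 8
Reactants: 13 bis-TIPS ciwujiatone
Product: 14 ciwujiatone, [(3R,4R,5S)-5-(4-hydroxy-3,5-dimethoxyphenyl)-4-(hydroxymethyl)tetrahydrofuran-3-yl](4-hydroxy-3,5-dimethoxyphenyl)methanone
Conditions: TBAF/AcOH (1:1, 2.5 equiv), THF, 0 °C
Reagents that add atoms: none
Why: Fluoride-induced cleavage of the two aryl silyl ethers, buffered with acetic acid so that neither the epimerisable C4–H next to the ketone nor the p-hydroxybenzylic C2–O1 bond is exposed to free phenoxide or basic fluoride.

Compound list
1 | 4-bromo-2,6-dimethoxyphenol | COc1cc(Br)cc(OC)c1O | starting material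
2 | (4-bromo-2,6-dimethoxyphenoxy)triisopropylsilane | COc1cc(Br)cc(OC)c1O[Si](C(C)C)(C(C)C)C(C)C | intermediate
3 | prop-2-yn-1-ol | OCC#C | starting material
4 | 3-[3,5-dimethoxy-4-(triisopropylsilyloxy)phenyl]prop-2-yn-1-ol | OCC#Cc1cc(OC)c(O[Si](C(C)C)(C(C)C)C(C)C)c(OC)c1 | intermediate
5 | (Z)-3-[3,5-dimethoxy-4-(triisopropylsilyloxy)phenyl]prop-2-en-1-ol | OC/C=C\c1cc(OC)c(O[Si](C(C)C)(C(C)C)C(C)C)c(OC)c1 | intermediate
6 | (Z)-3-Ar-prop-2-en-1-yl bromoacetate (not isolated) | BrCC(=O)OC/C=C\c1cc(OC)c(O[Si](C(C)C)(C(C)C)C(C)C)c(OC)c1 | intermediate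
7 | (Z)-3-Ar-prop-2-en-1-yl diazoacetate | [N-]=[N+]=CC(=O)OC/C=C\c1cc(OC)c(O[Si](C(C)C)(C(C)C)C(C)C)c(OC)c1 | intermediate
8 | (1S,5R,6S)-6-Ar-3-oxabicyclo[3.1.0]hexan-2-one, aryl endo | O=C1OC[C@@H]2[C@H](c3cc(OC)c(O[Si](C(C)C)(C(C)C)C(C)C)c(OC)c3)[C@H]12 | intermediate
9 | O-methylidene oxocarbenium triflate of (S)-Ar[(3R)-5-(trimethylsilyloxy)-2,3-dihydrofuran-3-yl]methanol (not isolated) | C=[O+][C@H](c2cc(OC)c(O[Si](C(C)C)(C(C)C)C(C)C)c(OC)c2)[C@H]1COC(O[Si](C)(C)C)=C1.[O-]S(=O)(=O)C(F)(F)F | intermediate
10 | (3aR,4S,6aR)-4-Ar-tetrahydro-1H,3H-furo[3,4-c]furan-1-one | O=C1OC[C@H]2[C@@H]1CO[C@@H]2c3cc(OC)c(O[Si](C(C)C)(C(C)C)C(C)C)c(OC)c3 | intermediate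
11 | [3,5-dimethoxy-4-(triisopropylsilyloxy)phenyl]lithium (not isolated) | COc1cc([Li])cc(OC)c1O[Si](C(C)C)(C(C)C)C(C)C | intermediate
12 | lithium hemiketalate from addition of 11 to 10, hemiketal carbon undefined and lost on opening (not isolated) | [Li+].[O-]C1(c3cc(OC)c(O[Si](C(C)C)(C(C)C)C(C)C)c(OC)c3)OC[C@H]2[C@@H]1CO[C@@H]2c4cc(OC)c(O[Si](C(C)C)(C(C)C)C(C)C)c(OC)c4 | intermediate
13 | [(3R,4R,5S)-5-Ar-4-(hydroxymethyl)tetrahydrofuran-3-yl](Ar)methanone | COc1cc(C(=O)[C@H]2CO[C@H](c3cc(OC)c(O[Si](C(C)C)(C(C)C)C(C)C)c(OC)c3)[C@H]2CO)cc(OC)c1O[Si](C(C)C)(C(C)C)C(C)C | intermediate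
14 | ciwujiatone | COc1cc(C(=O)[C@H]2CO[C@H](c3cc(OC)c(O)c(OC)c3)[C@H]2CO)cc(OC)c1O | target

Total step count: 8. Longest linear sequence: 8 steps (1 → 2 → 4 → 5 → 7 → 8 → 10 → 13 → 14). Compound 2 is used a second time in step 7.

Steps most likely to fail

1. Step 6.
- **What may go wrong:** the singly activated cyclopropane may open too slowly. The developing benzylic cation may also be discharged by proton loss, arene alkylation or endo/exo scrambling before formaldehyde is captured.
- **Fallback:** known chemistry, with a carbene C–H insertion in place of the cationic annulation. It sets out from 8 and comes back at 10. Acid-catalysed solvolytic opening of 8 in methanol (cat. TfOH, MeOH/(CF3)2CHOH, rt), a nucleophilic ring opening of a donor–acceptor cyclopropane with inversion, should give the methyl ether lactone F1. LiHMDS and CF3CO2CH2CF3 (THF, −78 °C) give the α-trifluoroacetyl lactone F2. With MsN3 and Et3N in MeCN this undergoes detrifluoroacetylative diazo transfer to the α-diazolactone F3. Rh2(OAc)4 in refluxing CH2Cl2 then forms the same C–C bond by 1,5 C–H insertion of the rhodium carbene into the OCH3 group. The cis ring fusion is again enforced, and 10 results.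

2. Step 7.
- **What may go wrong:** α-deprotonation of the lactone by the aryllithium, a second addition after premature collapse of the hemiketalate, or base-induced epimerisation at C4 in the keto alkoxide.
- **Fallback:** it sets out from 10 and comes back at 14. Aminolysis with MeNH(OMe)·HCl/i-PrMgCl (THF, −20 °C) should give the hydroxy Weinreb amide F4. TESCl/imidazole gives its triethylsilyl ether F5. Aryllithium 11 adds once to the chelating amide to give the tris-silylated ketone F6. The buffered fluoride conditions of step 8 then remove all three silyl groups and deliver 14.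

3. Step 5.
- **What may go wrong:** poor facial selectivity with the bulky electron-rich aryl group, carbene attack on the arene, or carbene dimerisation.
- **Fallback:** it sets out from 5 and comes back at 8. The first operation is a hydroxyl-directed enantioselective zinciocyclopropanation of 5. It uses the gem-dizinc carbenoid from CHI3 and Et2Zn with stoichiometric (4R,5R)-2-butyl-N,N,N',N'-tetramethyl-1,3,2-dioxaborolane-4,5-dicarboxamide. The ligand sense is assigned by analogy with cinnamyl alcohol, and zinc ends cis to the CH2O arm. An I2 quench should give the all-cis iodocyclopropylmethanol F7. Deprotonation and iodine–lithium exchange with retention (n-BuLi, then t-BuLi, Et2O, −78 °C) and CO2 give the hydroxy acid F8, which lactonises on acidic work-up to 8.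

Further compounds
F1 | step 6 | (4R)-4-[(S)-Ar(methoxy)methyl]dihydrofuran-2(3H)-one | O=C1C[C@H](CO1)[C@H](OC)c2cc(OC)c(O[Si](C(C)C)(C(C)C)C(C)C)c(OC)c2
F2 | step 6 | (4R)-4-[(S)-Ar(methoxy)methyl]-3-(trifluoroacetyl)dihydrofuran-2(3H)-one (C3 undefined, enolised) | O=C1C(C(=O)C(F)(F)F)[C@H](CO1)[C@H](OC)c2cc(OC)c(O[Si](C(C)C)(C(C)C)C(C)C)c(OC)c2
F3 | step 6 | (4R)-3-diazo-4-[(S)-Ar(methoxy)methyl]dihydrofuran-2(3H)-one | O=C1C(=[N+]=[N-])[C@H](CO1)[C@H](OC)c2cc(OC)c(O[Si](C(C)C)(C(C)C)C(C)C)c(OC)c2
F4 | step 7 | (3R,4R,5S)-5-Ar-4-(hydroxymethyl)-N-methoxy-N-methyltetrahydrofuran-3-carboxamide | CON(C)C(=O)[C@H]1CO[C@H](c2cc(OC)c(O[Si](C(C)C)(C(C)C)C(C)C)c(OC)c2)[C@H]1CO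
F5 | step 7 | (3R,4R,5S)-5-Ar-N-methoxy-N-methyl-4-[(triethylsilyloxy)methyl]tetrahydrofuran-3-carboxamide | CON(C)C(=O)[C@H]1CO[C@H](c2cc(OC)c(O[Si](C(C)C)(C(C)C)C(C)C)c(OC)c2)[C@H]1CO[Si](CC)(CC)CC
F6 | step 7 | {(3R,4R,5S)-5-Ar-4-[(triethylsilyloxy)methyl]tetrahydrofuran-3-yl}(Ar)methanone | COc1cc(C(=O)[C@H]2CO[C@H](c3cc(OC)c(O[Si](C(C)C)(C(C)C)C(C)C)c(OC)c3)[C@H]2CO[Si](CC)(CC)CC)cc(OC)c1O[Si](C(C)C)(C(C)C)C(C)C
F7 | step 5 | [(1S,2R,3S)-2-Ar-3-iodocyclopropyl]methanol (all-cis) | OC[C@@H]1[C@H](c2cc(OC)c(O[Si](C(C)C)(C(C)C)C(C)C)c(OC)c2)[C@@H]1I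
F8 | step 5 | (1S,2S,3R)-2-Ar-3-(hydroxymethyl)cyclopropane-1-carboxylic acid (all-cis) | OC[C@@H]1[C@H](c2cc(OC)c(O[Si](C(C)C)(C(C)C)C(C)C)c(OC)c2)[C@@H]1C(O)=O
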